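# Proposed total synthesis of CNP0386920.1 (compound 27)

Atom numbering follows the target SMILES: C1 (CHOAc), C2 (CH2), C3 (C(Me)OAc), C4 (CH2), C5 (ring-fusion CH), C6 (CH2), C7 (C=O), C8=C9, C10, C11, N12 (NMe), C13, C14, C15, C16 (quaternary). Ring A is C1–C5 with C16, ring B is C5–C8 with C16, ring C is C8–C16.

## Analysis of the target

Compound 27 is a tricycle in which a cyclohexane (ring A) and a cyclopentanone (ring B) share the C5–C16 bond. A nine-membered N-methyl azonine (ring C) is attached through the quaternary carbon C16 and through C8, whose exocyclic C8=C9 double bond is conjugated with the C7 ketone. There are four stereocentres, C1, C3, C5 and C16. The C1 acetoxy group, the C3 acetoxy group, C6 on C5 and C8 on C16 all lie on one face of ring A (a cis hydrindanone and a cis-1,3-diol diacetate), while C15 and the C3 methyl group lie on the other. The C8=C9 alkene is a further stereo-element: C10 is cis to C16 and trans to C7, an E enone that is a cis alkene inside ring C. Sensitive points are the tertiary acetate at C3 (ionisation under strong acid), the enone (conjugate addition, E/Z equilibration), the vinylogously acidic C10 hydrogens (a leaving group on C11, the ring nitrogen included, can be expelled) and the tertiary amine (N-oxidation). The hard parts are the quaternary C16, which belongs to all three rings and is flanked by C1 and C5, the medium ring, and an order of events in which oxidant and hydride act before the enone and the amine exist. The strategy rests on ring A: oxygen on C1 next to quaternary C16, C8 cis to that oxygen, C6 cis to C8 and a methyl group on C3 are the pattern of the endo adduct of a 1-oxy-3-methylbuta-1,3-diene with a Z-configured C5=C16 enal.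

## Retrosynthetic reasoning

**N12–C13.** Compound 27 is traced back to the amino iodide 26, which comes through salt 25 from the carbamate-protected chloride 24. The cut is not placed at C11–N12, because a leaving group on C11 would sit next to the acidic C10 hydrogens of the enone and would be eliminated. C13 is an ordinary primary carbon. In the precursor the E alkene already holds the C9–C11 arm on the side of the C13–C15 arm. The forward step must close a nine-membered ring by N-alkylation at high dilution without harming the acetates.

**C7–C8.** Ring B of 24 is opened to the alkynyl aldehyde 23. An aldol-type construction of the alkylidene would have to tell C6 from C8 and control the alkene geometry. Adding the formyl C–H bond of C7 across C8≡C9 does both: the acyl group can reach only C8 in a five-membered closure, and cis addition puts C10 trans to C7. The forward reaction is a rhodium-catalysed intramolecular hydroacylation on a substrate whose C6 and C8 arms are already cis on ring A.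

**Ring A oxygen pattern.** Aldehyde 23 is the hydrolysis product of enol ether 22, and the acetates of 22 come from diol 21. The tertiary alcohol of 21 is traced to the syn epoxy alcohol 20 (hydride at C2) and on to allylic alcohol 19, so that the C1 hydroxyl sets C3. These operations are placed before the enone and the free amine exist, because the oxidant would attack the amine and hydride would reduce the ketone. The enol ether is a latent aldehyde that survives fluoride, peroxide, hydride and acylation. Alcohol 19 is unmasked from silyl ether 18.

**C6–C7.** C7 is removed from 18 by a Wittig disconnection at C6=C7, which leads to aldehyde 17 and, one oxidation level up, to ester 16. The ester carbon of the cycloadduct becomes C6, so only one carbon is added.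

**C9–C10 and N-methyl.** Carbamate 16 is demethylated at nitrogen to 15, and 15 is cut at C9–C10 into terminal alkyne 11 and the two-carbon electrophile 12, which brings C10, C11 and protected N12. The bond is made at this stage, where the only electrophile in 11 is a hindered ester, and not later, when an aldehyde or an acid-labile enol ether would be present.

**C8≡C9.** Alkyne 11 is the one-carbon homologue of aldehyde 10: C8 is the formyl carbon of the cycloadduct and C9 is added.

**C1–C16 and C4–C5 (key).** Ring A of 10 is disconnected into dienophile 7 and diene 9. This creates C1, C5 and quaternary C16 in one step from achiral, acyclic partners and leaves C2=C3 where the C3 oxygen is later introduced. The forward reaction must be regioselective (C4 to C5), endo-selective, face-selective on the enal, and must keep the Z geometry of 7.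

**Starting materials.** Dienophile 7 is the open-chain methyl ester of hydroxybutenolide 6, whose ring guarantees the Z geometry. Compound 6 is the photo-oxygenation product of the 3-alkylfuran 4 (through endoperoxide 5), and 4 comes from 1 and 2 by way of 3. Diene 9 is the silyl dienol ether of aldehyde 8.

## Alternatives that were turned down

**Alternative 1:** Ring C would be cut at C14–C15. The ammonium tosylate A2, with a vinyl group on C16 and an allyl group on nitrogen, would be closed by a ruthenium carbene catalyst to the 14,15-didehydro compound A1, and C14=C15 would then be saturated.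
- For: metathesis is reversible, so oligomers can return to the ring, which an irreversible N-alkylation cannot offer. Protonation of the amine protects the catalyst. On reliability of the medium-ring closure this alternative is probably at least as good as the chosen end game.
- Against: the C16 vinyl group is neopentyl-like and loads onto ruthenium slowly. C14=C15 must afterwards be reduced beside the enone C8=C9, an extra step that depends on chemoselectivity. The disconnection does not say how C1, C5 and C16 are set.
- In exchange the chosen strategy sets the three ring A stereocentres in one catalytic step, and its last step gives 27 itself.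

**Alternative 2:** Ring B would arise by one-carbon ring expansion. The ring A-fused dichlorocyclobutanone A4 would take up C6 from diazomethane A5 between C5 and C7 to give the dichlorocyclopentanone A3.
- For: the carbon without chlorine migrates dependably. A ketene [2+2] cycloaddition to a ring A alkene gives A4 with cis fusion and quaternary C16 in one step. The chlorines on C8 allow a regiospecific C8 enolate for building C8=C9. On regiocontrol at C8 this matches hydroacylation and beats an aldol on a plain ketone.
- Against: A3 has no oxygen on C1. Its alkene C1=C2 lies between the fully substituted C16 and C3, so placing oxygen on C1 and hydrogen on C2 from the right face has no clear bias. The absolute configuration must come from C3 alone, made enantioenriched beforehand and steering the cycloaddition from a distance. A5 is hazardous on scale, and ring C is still to be built.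
- The chosen route sets C1, C5 and C16 together and uses the C1 oxygen to direct the C3 oxygen.

**Alternative 3:** Ring B would come from a Pauson–Khand reaction with the C1 oxygen as tether. The enyne ether A7 (alkyne carbons C5 and C6, alkene C16=C8) would give the oxabicyclic cyclopentenone A6, forming C5–C16, C6–C7 and C7–C8 at once.
- For: three C–C bonds and quaternary C16 in one step, with the C1 stereocentre on the tether where it can direct. In bonds formed per step it beats the cycloaddition chosen here.
- Against: 1,1-disubstituted alkenes are sluggish partners, and induction from a single tether substituent is usually modest. In A6 ring A is still open (C3–C4 must be made after the tether bond to C4 is cut), C5 is still sp2, C8 is a methylene that must later become the alkylidene, and C1 needs its own asymmetric step beforehand.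
- The chosen strategy builds ring A first with all three stereocentres, so ring B closes on a rigid scaffold by a reaction that also fixes the C8=C9 geometry.

Key step: step 5

Remark on the chemistry: the facial sense of step 5 is assigned from the accepted formyl C–H···O binding model of 2-substituted enals to oxazaborolidinium ions; if the sense proved opposite, the (S) catalyst would be used without other change.

## Route

Step 1
Reactants: 1 3-bromofuran; 2 1-bromo-3-chloropropane
Product: 4 3-(3-chloropropyl)furan, via furan-3-yllithium 3 (not isolated)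
Conditions: t-BuLi (2.0 equiv), THF, −78 °C; then 2 (3 equiv), DMPU, −78 → −40 °C
Reagents that add atoms: none
Why: Bromine–lithium exchange gives the 3-lithiofuran, which keeps its position below about −40 °C and is alkylated (SN2) at the C–Br end of 2, bromide being by far the better leaving group.

Step 2
Reactants: 4 3-(3-chloropropyl)furan
Product: 6 4-(3-chloropropyl)-5-hydroxyfuran-2(5H)-one, via furan endoperoxide 5 (not isolated)
Conditions: O2, hν (visible), tetraphenylporphyrin (cat.), i-Pr2NEt, CH2Cl2, −78 °C → rt
Reagents that add atoms: dioxygen, O=O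
Why: Singlet oxygen adds [4+2] to the furan; the hindered base removes the less hindered bridgehead proton, remote from the alkyl group (Kornblum–DeLaMare-type fragmentation), so the lactol carbon ends up next to the alkylated carbon.

Step 3
Reactants: 6 4-(3-chloropropyl)-5-hydroxyfuran-2(5H)-one
Product: 7 methyl (Z)-6-chloro-3-formylhex-2-enoate
Conditions: MeI, K2CO3, DMF, 0 °C, dark, short reaction time
Reagents that add atoms: iodomethane, CI
Why: In base the lactol opens to the cis-formyl carboxylate, whose O-alkylation gives the open-chain ester (carboxylate alkylation of a ring–chain tautomer); the Z geometry is inherited from the ring, and cold, dark conditions limit isomerisation.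

Step 4
Reactants: 8 3-methylbut-2-enal
Product: 9 (E)-tert-butyldimethyl[(3-methylbuta-1,3-dien-1-yl)oxy]silane
Conditions: TBSOTf, Et3N, Et2O, 0 °C → rt
Reagents that add atoms: tert-butyldimethylsilyl trifluoromethanesulfonate, CC(C)(C)[Si](C)(C)OS(=O)(=O)C(F)(F)F
Why: O-silylation followed by γ-deprotonation by the amine (silyl dienol ether formation) gives mainly the E diene; any Z isomer is inert as a diene and is covered by using 9 in excess.

Step 5
Reactants: 7 methyl (Z)-6-chloro-3-formylhex-2-enoate; 9 (E)-tert-butyldimethyl[(3-methylbuta-1,3-dien-1-yl)oxy]silane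
Product: 10 methyl (1R,5S,6R)-5-[(tert-butyldimethylsilyl)oxy]-6-(3-chloropropyl)-6-formyl-3-methylcyclohex-3-ene-1-carboxylate
Conditions: (R)-3,3-diphenyl-1-(2-methylphenyl)tetrahydro-1H,3H-pyrrolo[1,2-c][1,3,2]oxazaborole [from (R)-α,α-diphenylprolinol] (20 mol %) + HNTf2 (17 mol %), 9 (2 equiv), CH2Cl2, −78 → −40 °C
Reagents that add atoms: none
Why: The oxazaborolidinium ion binds the formyl oxygen of 7, the more basic carbonyl, which puts the largest LUMO coefficient on C5; the electron-rich terminus C4 of 9 therefore bonds to C5 and the oxygen-bearing terminus C1 to C16, a regiochemistry reinforced by the 3-methyl group. The reaction is a concerted, asynchronous, suprafacial [4+2] cycloaddition that closes ring A by forming C1–C16 and C4–C5 together, so no separate cyclisation mode has to be chosen. The closest known reaction type is the cationic oxazaborolidine-catalysed Diels–Alder reaction of 1-silyloxy dienes with 2-substituted enals. C16 is set by the catalyst: in the binding model the s-trans enal lies over one aryl group, and the (R) catalyst leaves open the Si face at C16, the face that 10 requires. C5 follows from suprafacial addition to the Z alkene, which keeps C6 cis to C8. C1 follows from the endo transition state, in which both carbonyl groups of 7 lie under the E diene, so the silyloxy group ends up cis to C8. The step needs the Z geometry of 7 to survive and cycloaddition to win over 1,2-addition to the formyl group; low temperature, a slight deficit of HNTf2 (no free strong acid) and the robust silyl group are meant to secure this.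

Step 6
Reactants: 10 (cycloadduct)
Product: 11 methyl (1R,5S,6S)-5-[(tert-butyldimethylsilyl)oxy]-6-(3-chloropropyl)-6-ethynyl-3-methylcyclohex-3-ene-1-carboxylate
Conditions: dimethyl (1-diazo-2-oxopropyl)phosphonate, K2CO3, MeOH, 0 °C → rt
Reagents that add atoms: dimethyl (1-diazo-2-oxopropyl)phosphonate, COP(=O)(OC)C(=[N+]=[N-])C(C)=O
Why: Ohira–Bestmann form of the Seyferth–Gilbert homologation: the diazomethylphosphonate anion made in the flask adds to the C8 aldehyde, and cycloelimination, loss of N2 and a 1,2-hydrogen shift give C8≡C9. The aldehyde has no α-hydrogen, and carbonate is too weak to epimerise C5 next to the ester.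

Step 7
Reactants: 11 (alkynyl ester); 12 tert-butyl 1,2,3-oxathiazolidine-3-carboxylate 2,2-dioxide
Product: 15 methyl (1R,5S,6S)-6-{4-[(tert-butoxycarbonyl)amino]but-1-yn-1-yl}-5-[(tert-butyldimethylsilyl)oxy]-6-(3-chloropropyl)-3-methylcyclohex-3-ene-1-carboxylate, via lithium acetylide 13 (not isolated), via lithium N-sulfamate 14 (not isolated)
Conditions: LiN(i-Pr)2 (1.05 equiv), THF, −78 °C; 12, −78 °C → rt; then 10% aq. citric acid, rt
Reagents that add atoms: none
Why: The alkyne C–H is kinetically by far the most acidic site, and the hindered amide base does not add to the ester. The acetylide opens the cyclic sulfamidate by SN2 at its O-bearing carbon, and mild acid hydrolyses the N-sulfamate, so C10, C11 and N12 arrive in one operation.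

Step 8
Reactants: 15 (NH carbamate)
Product: 16 methyl (1R,5S,6S)-6-{4-[(tert-butoxycarbonyl)(methyl)amino]but-1-yn-1-yl}-5-[(tert-butyldimethylsilyl)oxy]-6-(3-chloropropyl)-3-methylcyclohex-3-ene-1-carboxylate
Conditions: NaH, MeI, DMF, 0 °C → rt
Reagents that add atoms: iodomethane, CI
Why: N-Methylation of the carbamate anion; cyclisation onto C13–Cl would need a nine-membered ring containing the alkyne and does not compete.

Step 9
Reactants: 16 (N-methyl carbamate ester)
Product: 17 tert-butyl N-(4-{2-[(tert-butyldimethylsilyl)oxy]-1-(3-chloropropyl)-6-formyl-4-methylcyclohex-3-en-1-yl}but-3-yn-1-yl)-N-methylcarbamate (ring configuration as in 16)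
Conditions: i-Bu2AlH (1.1 equiv), CH2Cl2, −78 °C; aq. potassium sodium tartrate (KNaC4H4O6)
Reagents that add atoms: none
Why: Partial reduction: the hindered ester gives a tetrahedral aluminate that is stable at −78 °C and releases the aldehyde on work-up; carbamate, alkyne and chloride are untouched.

Step 10
Reactants: 17 (C6 aldehyde)
Product: 18 tert-butyl N-(4-{2-[(tert-butyldimethylsilyl)oxy]-1-(3-chloropropyl)-6-(2-methoxyethenyl)-4-methylcyclohex-3-en-1-yl}but-3-yn-1-yl)-N-methylcarbamate (E/Z mixture at the enol ether)
Conditions: MeOCH2PPh3Cl, KN(SiMe3)2, THF, 0 °C; then 17, −78 → 0 °C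
Reagents that add atoms: (methoxymethyl)triphenylphosphonium chloride, COC[P+](c1ccccc1)(c1ccccc1)c1ccccc1.[Cl-]
Why: Wittig methoxymethylenation adds C7 as a base-stable latent aldehyde; both enol ether isomers converge later, and adding the aldehyde cold to pre-formed ylide limits enolisation at C5.

Step 11
Reactants: 18 (silyl ether)
Product: 19 tert-butyl N-(4-{1-(3-chloropropyl)-2-hydroxy-6-(2-methoxyethenyl)-4-methylcyclohex-3-en-1-yl}but-3-yn-1-yl)-N-methylcarbamate
Conditions: Bu4NF, THF, rt
Reagents that add atoms: none
Why: Fluoride desilylation frees the C1 allylic alcohol; no other group is fluoride-labile under these conditions.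

Step 12
Reactants: 19 (allylic alcohol)
Product: 20 syn epoxy alcohol (C2–C3 epoxide on the face of the C1 hydroxyl; otherwise as 19)
Conditions: VO(acac)2 (5 mol %), t-BuOOH (in decane), CH2Cl2, 0 °C → rt
Reagents that add atoms: tert-butyl hydroperoxide, CC(C)(C)OO
Why: Hydroxyl-directed epoxidation: the vanadium alkoxide of C1–OH delivers the peroxide oxygen to the face of C2=C3 syn to the hydroxyl, which sets the C3–O bond cis to C1–O. The enol ether and the alkyne lack an allylic hydroxyl and react far more slowly.

Step 13
Reactants: 20 (epoxy alcohol)
Product: 21 tert-butyl N-(4-{1-(3-chloropropyl)-2,4-dihydroxy-6-(2-methoxyethenyl)-4-methylcyclohexyl}but-3-yn-1-yl)-N-methylcarbamate (C1 and C3 hydroxyls cis)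
Conditions: LiAlH4, Et2O, 0 °C → rt
Reagents that add atoms: none
Why: Hydride attacks the secondary C2 in an SN2, trans-diaxial opening anti to the epoxide oxygen and leaves the C3–O bond intact, so the tertiary alcohol is cis to C1–OH. In ether at low temperature a primary chloride and a carbamate are reduced much more slowly than an epoxide.

Step 14
Reactants: 21 (diol)
Product: 22 diacetate of 21 (acetoxy groups on C1 and C3)
Conditions: Ac2O, Et3N, DMAP, CH2Cl2, rt → 40 °C
Reagents that add atoms: acetic anhydride, CC(=O)OC(C)=O
Why: DMAP-catalysed acylation acetylates the secondary and the equatorial tertiary alcohol. This installs both target acetates and blocks C1–OH, which would otherwise form a lactol with the C7 aldehyde.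

Step 15
Reactants: 22 (enol ether diacetate)
Product: 23 tert-butyl N-(4-{2,4-diacetoxy-1-(3-chloropropyl)-4-methyl-6-(2-oxoethyl)cyclohexyl}but-3-yn-1-yl)-N-methylcarbamate
Conditions: HCl (1 M aq), THF, 0 °C → rt
Reagents that add atoms: water, O
Why: Enol ether hydrolysis (protonation at C6, hydration of the oxocarbenium ion, loss of methanol) unveils the C7 aldehyde; dilute aqueous acid does not cleave the carbamate or the tertiary acetate.

Step 16
Reactants: 23 (alkynyl aldehyde)
Product: 24 (E)-1-{3-[(tert-butoxycarbonyl)(methyl)amino]propylidene}-7a-(3-chloropropyl)-5-methyl-2-oxooctahydro-1H-indene-5,7-diyl diacetate (cis ring fusion)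
Conditions: [Rh(dppe)]2(BF4)2 (5 mol %), acetone, rt → 50 °C
Reagents that add atoms: none
Why: Intramolecular hydroacylation of a 5-alkynal (5-exo closure): the formyl C–H bond adds oxidatively to monovalent rhodium, cis hydrometalation places hydride on C9 and rhodium on C8, and reductive elimination forms C7–C8. The cis addition gives the E enone with C10 cis to C16, and the ring fusion is cis because C6 and C8 are cis on ring A.

Step 17
Reactants: 24 (chloro enone carbamate)
Product: 27 CNP0386920.1, via amine hydrochloride 25 (not isolated), via iodo amine 26 (not isolated)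
Conditions: HCl (4 M in 1,4-dioxane), 0 °C, 30 min, evaporate; then NaI, K2CO3, MeCN (2 mM), 60 °C
Reagents that add atoms: none
Why: Short exposure to anhydrous HCl removes the carbamate at a rate that tertiary alkyl esters tolerate. Halide exchange then gives the iodide, and the secondary amine closes ring C by intramolecular N-alkylation at C13 (nine-membered, exo-tet), helped by the E alkene and quaternary C16, which hold both arms on one side.

## Compound list

1 | 3-bromofuran | Brc1ccoc1 | starting material
2 | 1-bromo-3-chloropropane | ClCCCBr | starting material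
3 | furan-3-yllithium | [Li]c1ccoc1 | intermediate (not isolated)
4 | 3-(3-chloropropyl)furan | ClCCCc1ccoc1 | intermediate
5 | 5-(3-chloropropyl)-2,3,7-trioxabicyclo[2.2.1]hept-5-ene (racemic) | ClCCCC1=CC2OOC1O2 | intermediate (not isolated)
6 | 4-(3-chloropropyl)-5-hydroxyfuran-2(5H)-one (racemic lactol) | O=C1OC(O)C(CCCCl)=C1 | intermediate
7 | methyl (Z)-6-chloro-3-formylhex-2-enoate | O=C/C(CCCCl)=C\C(=O)OC | intermediate
8 | 3-methylbut-2-enal | CC(C)=CC=O | starting material
9 | (E)-tert-butyldimethyl[(3-methylbuta-1,3-dien-1-yl)oxy]silane | C=C(C)/C=C/O[Si](C)(C)C(C)(C)C | intermediate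
10 | methyl (1R,5S,6R)-5-[(tert-butyldimethylsilyl)oxy]-6-(3-chloropropyl)-6-formyl-3-methylcyclohex-3-ene-1-carboxylate | CC(C)(C)[Si](C)(C)O[C@H]1C=C(C)C[C@@H](C(=O)OC)[C@]1(C=O)CCCCl | intermediate
11 | methyl (1R,5S,6S)-5-[(tert-butyldimethylsilyl)oxy]-6-(3-chloropropyl)-6-ethynyl-3-methylcyclohex-3-ene-1-carboxylate | CC(C)(C)[Si](C)(C)O[C@H]1C=C(C)C[C@@H](C(=O)OC)[C@]1(C#C)CCCCl | intermediate
12 | tert-butyl 1,2,3-oxathiazolidine-3-carboxylate 2,2-dioxide | CC(C)(C)OC(=O)N1CCOS1(=O)=O | starting material
13 | lithium acetylide of 11 (lithium on C9) | CC(C)(C)[Si](C)(C)O[C@H]1C=C(C)C[C@@H](C(=O)OC)[C@]1(C#C[Li])CCCCl | intermediate (not isolated)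
14 | lithium N-sulfamate of 15 (SO3Li on N12) | CC(C)(C)[Si](C)(C)O[C@H]1C=C(C)C[C@@H](C(=O)OC)[C@]1(C#CCCN(C(=O)OC(C)(C)C)S(=O)(=O)[O-])CCCCl.[Li+] | intermediate (not isolated)
15 | methyl (1R,5S,6S)-6-{4-[(tert-butoxycarbonyl)amino]but-1-yn-1-yl}-5-[(tert-butyldimethylsilyl)oxy]-6-(3-chloropropyl)-3-methylcyclohex-3-ene-1-carboxylate | CC(C)(C)[Si](C)(C)O[C@H]1C=C(C)C[C@@H](C(=O)OC)[C@]1(C#CCCNC(=O)OC(C)(C)C)CCCCl | intermediate
16 | methyl (1R,5S,6S)-6-{4-[(tert-butoxycarbonyl)(methyl)amino]but-1-yn-1-yl}-5-[(tert-butyldimethylsilyl)oxy]-6-(3-chloropropyl)-3-methylcyclohex-3-ene-1-carboxylate | CC(C)(C)[Si](C)(C)O[C@H]1C=C(C)C[C@@H](C(=O)OC)[C@]1(C#CCCN(C)C(=O)OC(C)(C)C)CCCCl | intermediate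
17 | tert-butyl N-(4-{2-[(tert-butyldimethylsilyl)oxy]-1-(3-chloropropyl)-6-formyl-4-methylcyclohex-3-en-1-yl}but-3-yn-1-yl)-N-methylcarbamate (silyloxy, alkynyl and formyl arms mutually cis) | CC(C)(C)[Si](C)(C)O[C@H]1C=C(C)C[C@@H](C=O)[C@]1(C#CCCN(C)C(=O)OC(C)(C)C)CCCCl | intermediate
18 | tert-butyl N-(4-{2-[(tert-butyldimethylsilyl)oxy]-1-(3-chloropropyl)-6-(2-methoxyethenyl)-4-methylcyclohex-3-en-1-yl}but-3-yn-1-yl)-N-methylcarbamate (E/Z mixture at the enol ether) | CC(C)(C)[Si](C)(C)O[C@H]1C=C(C)C[C@@H](C=COC)[C@]1(C#CCCN(C)C(=O)OC(C)(C)C)CCCCl | intermediate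
19 | tert-butyl N-(4-{1-(3-chloropropyl)-2-hydroxy-6-(2-methoxyethenyl)-4-methylcyclohex-3-en-1-yl}but-3-yn-1-yl)-N-methylcarbamate | O[C@H]1C=C(C)C[C@@H](C=COC)[C@]1(C#CCCN(C)C(=O)OC(C)(C)C)CCCCl | intermediate
20 | syn C2–C3 epoxide of 19 (epoxide oxygen cis to the C1 hydroxyl) | O[C@H]1[C@H]2O[C@@]2(C)C[C@@H](C=COC)[C@]1(C#CCCN(C)C(=O)OC(C)(C)C)CCCCl | intermediate
21 | tert-butyl N-(4-{1-(3-chloropropyl)-2,4-dihydroxy-6-(2-methoxyethenyl)-4-methylcyclohexyl}but-3-yn-1-yl)-N-methylcarbamate (hydroxyls cis) | O[C@H]1C[C@@](C)(O)C[C@@H](C=COC)[C@]1(C#CCCN(C)C(=O)OC(C)(C)C)CCCCl | intermediate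
22 | diacetate of 21 | CC(=O)O[C@H]1C[C@@](C)(OC(C)=O)C[C@@H](C=COC)[C@]1(C#CCCN(C)C(=O)OC(C)(C)C)CCCCl | intermediate
23 | tert-butyl N-(4-{2,4-diacetoxy-1-(3-chloropropyl)-4-methyl-6-(2-oxoethyl)cyclohexyl}but-3-yn-1-yl)-N-methylcarbamate | CC(=O)O[C@H]1C[C@@](C)(OC(C)=O)C[C@@H](CC=O)[C@]1(C#CCCN(C)C(=O)OC(C)(C)C)CCCCl | intermediate
24 | (E)-1-{3-[(tert-butoxycarbonyl)(methyl)amino]propylidene}-7a-(3-chloropropyl)-5-methyl-2-oxooctahydro-1H-indene-5,7-diyl diacetate (cis-fused) | CC(=O)O[C@H]1C[C@@](C)(OC(C)=O)C[C@H]2CC(=O)/C(=C/CCN(C)C(=O)OC(C)(C)C)[C@]21CCCCl | intermediate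
25 | N-methylammonium chloride obtained from 24 by loss of the carbamate | CC(=O)O[C@H]1C[C@@](C)(OC(C)=O)C[C@H]2CC(=O)/C(=C/CC[NH2+]C)[C@]21CCCCl.[Cl-] | intermediate (not isolated)
26 | free secondary amine with 3-iodopropyl on C16 | CC(=O)O[C@H]1C[C@@](C)(OC(C)=O)C[C@H]2CC(=O)/C(=C/CCNC)[C@]21CCCI | intermediate (not isolated)
27 | CNP0386920.1 (cis-hydrindanone-fused N-methylazonine diacetate, E enone) | CC(=O)O[C@H]1C[C@@](C)(OC(C)=O)C[C@H]2CC(=O)/C3=C/CCN(C)CCC[C@@]321 | target

## Step count and risk assessment

Total: 17 steps. Longest linear sequence: 16 steps (steps 1–3 and 5–17); step 4 makes the diene in a one-step branch.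

**Step 5 (key step).** Most likely failures:
- addition of the diene terminus to the activated formyl carbon, or protodesilylation of the diene by the acidic catalyst, instead of cycloaddition;
- acid-promoted Z-to-E isomerisation of the dienophile before it reacts, which would invert C5 relative to C16;
- poor or reversed facial selectivity, because the cis ester must sit over the shielding aryl group of the catalyst.

Fallback (sets out from 7 and 9, returns at 10): the cycloaddition is run without acid in toluene at 20–60 °C, where the doubly activated dienophile should still react under control of the formyl group. This gives racemic 10 F1, which is resolved by preparative chromatography on a chiral stationary phase to give 10, at the cost of half the material.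

**Step 17.** Most likely failures: intermolecular N-alkylation (oligomerisation) outrunning closure of the medium ring; ionisation of the tertiary acetate during carbamate cleavage; base-induced vinylogous elimination of the amine.

Fallback (sets out from 24, returns at 27): ring C is closed by reductive amination instead of alkylation. NaI in acetone converts 24 into the iodide carbamate F2. N-Methylmorpholine N-oxide in MeCN oxidises the primary iodide to the C13 aldehyde carbamate F3. Brief HCl in dioxane gives the amino aldehyde hydrochloride F4, which is added slowly to NaBH(OAc)3 in 1,2-dichloroethane, so that the reversibly formed cyclic iminium ion is reduced to 27; this reagent does not reduce the ketone.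

**Step 16.** Most likely failures: decarbonylation of the acyl rhodium hydride, or slow insertion of the alkyne on the quaternary carbon, ending in catalyst death.

Fallback (sets out from 23, returns at 24): nickel-catalysed reductive cyclisation of the alkynal (Ni(cod)2, PBu3, Et3SiH, THF) forms C7–C8 with cis delivery of C7 and hydrogen across the alkyne and gives the allylic triethylsilyl ether F5 as a mixture of C7 epimers. HF·pyridine frees the allylic alcohol F6, and Dess–Martin periodinane oxidises it to 24.

**Step 13.** Most likely failure: reduction of the C13–Cl bond or of the carbamate competing with the slow opening of a hindered epoxide.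

Fallback (sets out from 20, returns at 21): the epoxide is opened by bromide at the secondary C2 (Li2NiBr4, THF) to the trans-diaxial bromohydrin F7. The C–Br bond is then reduced with Bu3SnH and AIBN in toluene at 80 °C, a radical chain that abstracts a secondary bromide far faster than a primary chloride, giving 21.

**Step 7.** Most likely failures: attack of the acetylide or the base on the ester, enolisation with epimerisation at C5, or attack of the acetylide on the carbamate carbonyl of 12 instead of on carbon.

Fallback (sets out from 11, returns at 18): the chain is attached after the ester is gone. i-Bu2AlH at −78 °C reduces 11 to the alkynyl aldehyde F8, and methoxymethylenation gives the enol ether F9. n-BuLi gives its lithium acetylide F10, which opens 12 to the lithium N-sulfamate F11. Hydrolysis with aqueous NaH2PO4, mild enough for the enol ether, gives the carbamate F12, and NaH with MeI then gives 18.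

Further compounds
F1 | step 5 | racemic 10 (1:1 mixture of 10 and its enantiomer) | CC(C)(C)[Si](C)(C)O[C@H]1C=C(C)C[C@@H](C(=O)OC)[C@]1(C=O)CCCCl.CC(C)(C)[Si](C)(C)O[C@@H]1C=C(C)C[C@H](C(=O)OC)[C@@]1(C=O)CCCCl
F2 | step 17 | 3-iodopropyl analogue of 24 | CC(=O)O[C@H]1C[C@@](C)(OC(C)=O)C[C@H]2CC(=O)/C(=C/CCN(C)C(=O)OC(C)(C)C)[C@]21CCCI
F3 | step 17 | C13 aldehyde (3-oxopropyl analogue of 24) | CC(=O)O[C@H]1C[C@@](C)(OC(C)=O)C[C@H]2CC(=O)/C(=C/CCN(C)C(=O)OC(C)(C)C)[C@]21CCC=O
F4 | step 17 | amino aldehyde hydrochloride from F3 | CC(=O)O[C@H]1C[C@@](C)(OC(C)=O)C[C@H]2CC(=O)/C(=C/CC[NH2+]C)[C@]21CCC=O.[Cl-]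
F5 | step 16 | allylic triethylsilyl ether (C7 carbinol silyl ether, E alkylidene, C7 epimers) | CC(=O)O[C@H]1C[C@@](C)(OC(C)=O)C[C@H]2CC(O[Si](CC)(CC)CC)/C(=C/CCN(C)C(=O)OC(C)(C)C)[C@]21CCCCl
F6 | step 16 | allylic alcohol (C7 carbinol, E alkylidene, C7 epimers) | CC(=O)O[C@H]1C[C@@](C)(OC(C)=O)C[C@H]2CC(O)/C(=C/CCN(C)C(=O)OC(C)(C)C)[C@]21CCCCl
F7 | step 13 | trans-diaxial bromohydrin (bromine on C2, hydroxyls on C1 and C3) | O[C@H]1[C@H](Br)[C@@](C)(O)C[C@@H](C=COC)[C@]1(C#CCCN(C)C(=O)OC(C)(C)C)CCCCl
F8 | step 7 | alkynyl aldehyde (C6 aldehyde of 11) | CC(C)(C)[Si](C)(C)O[C@H]1C=C(C)C[C@@H](C=O)[C@]1(C#C)CCCCl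
F9 | step 7 | terminal alkyne enol ether (E/Z mixture) | CC(C)(C)[Si](C)(C)O[C@H]1C=C(C)C[C@@H](C=COC)[C@]1(C#C)CCCCl
F10 | step 7 | lithium acetylide of F9 | CC(C)(C)[Si](C)(C)O[C@H]1C=C(C)C[C@@H](C=COC)[C@]1(C#C[Li])CCCCl
F11 | step 7 | lithium N-sulfamate of F12 | CC(C)(C)[Si](C)(C)O[C@H]1C=C(C)C[C@@H](C=COC)[C@]1(C#CCCN(C(=O)OC(C)(C)C)S(=O)(=O)[O-])CCCCl.[Li+]
F12 | step 7 | NH carbamate enol ether (N-demethyl 18) | CC(C)(C)[Si](C)(C)O[C@H]1C=C(C)C[C@@H](C=COC)[C@]1(C#CCCNC(=O)OC(C)(C)C)CCCCl
A1 | alternative 1 | 14,15-didehydro analogue of 27 | CC(=O)O[C@H]1C[C@@](C)(OC(C)=O)C[C@H]2CC(=O)/C3=C/CCN(C)C/C=C\[C@@]321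
A2 | alternative 1 | metathesis precursor, N-allyl-N-methylammonium tosylate with vinyl on C16 | CC(=O)O[C@H]1C[C@@](C)(OC(C)=O)C[C@H]2CC(=O)/C(=C/CC[NH+](C)CC=C)[C@]21C=C.Cc1ccc(cc1)S(=O)(=O)[O-]
A3 | alternative 2 | ring A-fused 2,2-dichlorocyclopentanone | C1=C[C@@](C)(O[Si](CC)(CC)CC)C[C@H]2CC(=O)C(Cl)(Cl)[C@]21CCCCl
A4 | alternative 2 | ring A-fused 2,2-dichlorocyclobutanone | C1=C[C@@](C)(O[Si](CC)(CC)CC)C[C@H]2C(=O)C(Cl)(Cl)[C@]21CCCCl
A5 | alternative 2 | diazomethane | C=[N+]=[N-]
A6 | alternative 3 | oxabicyclic cyclopentenone with quaternary C16 | C=C(C)C[C@@H]1OCC2=CC(=O)C[C@@]12CCCCl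
A7 | alternative 3 | enyne propargyl ether of the C1 carbinol | C=C(C)C[C@H](OCC#C)C(=C)CCCCl
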